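Remark on the chemistry (assumption): atom labels follow germacrane numbering (C8 lactone O–CH, C7 ring-fusion CH, C6 ester-bearing CH, C15 acetoxymethyl on C4, C14 methyl on C10, C12 lactone carbonyl, C13 exo-methylene), and 4-methyl hydrogen itaconate 16 and (S)-3-bromo-2-hydroxy-2-methylpropanoic acid 31 are taken as commercial.

## Analysis of the target

The target 42 is a germacranolide: a ten-membered carbocycle (C1–C10) with an E trisubstituted olefin C1=C10 and a second trisubstituted olefin C4=C5 in which C3 and C6 are cis within the ring (E by the sequence rule because C15 carries oxygen). It is fused at C7–C8 to an α-methylene-γ-butyrolactone (C11=C13, C12 carbonyl, lactone oxygen on C8). The ring carries three contiguous stereocentres, C6 (R), C7 (R) and C8 (S): the lactone is trans-fused (H7 and H8 anti), and in an open zigzag C5–C6–C7–C8–C9 the substituents O6, C11 and O8 are all syn. A fourth, remote stereocentre is the (R)-configured tertiary carbinol of the 2,3-dihydroxy-2-methylpropanoate on O6, which must come from a separate enantiopure building block. Sensitive groups are the exo-methylene lactone (a Michael acceptor), two allylic esters (C15 acetate and the C6 ester), the free 1,2-diol, and the 1,5-diene, which is prone to acid-induced transannular cyclisation and to Cope rearrangement on heating. The synthesis is hard for three reasons: a strained ten-membered ring must be closed, two olefin geometries must be fixed (one of them cis in the ring), and five oxygen functions (O6, O8, O12, O15 and the side-chain diol) must be told apart. The strategy rests on C6 being an allylic carbinol attached to the C4=C5 olefin: the C5–C6 bond is the retron of an alkenylmetal addition to a C6 aldehyde, so an alkenyl iodide at C5 and an aldehyde at C6 can be joined intramolecularly by chromium and nickel, closing the ring and creating C6 in one step.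

## Retrosynthetic reasoning

**Lactone and side-chain diol (42 ⇒ 41 ⇒ 38).** The last operations change only protecting groups and oxidation level. The side-chain diol of 42 is masked as the acetonide 41, and the C12–O8 lactone bond of 41 is traced back to the 1,4-diol 38 (primary allylic C12–OH, secondary C8–OH). Oxidation at C12 next to the C8 hydroxyl closes the five-membered ring by itself, and making the lactone last keeps the Michael acceptor out of every earlier step. O6 must already be acylated, because O6 and O8 are both 1,4 to C12 and would compete for the lactone.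

**Ester bond at O6 (38 ⇒ 37 ⇒ 30 + 35).** Diol 38 is taken back to its bis-silyl ether 37, and the bond between O6 and the side-chain carbonyl is cut to give ring alcohol 30 and acetonide acid 35. This separates the remote stereocentre into a small fragment of its own and leaves 30 with exactly one free hydroxyl. The forward esterification must acylate a hindered secondary allylic alcohol with a quaternary acid without touching C6.

**Ring closure at C5–C6 (30 ⇒ 28).** Cutting C5–C6 opens the ring to the iodo aldehyde 28. This bond is chosen because it removes the ring and the C6 stereocentre together, and because the forward addition delivers the free C6 hydroxyl that is acylated next. Aldehyde 28 already holds both olefins, the C15 acetate and the C11=C13 methylene in final form. The forward reaction must add an alkenylmetal to an enolisable, β-silyloxy aldehyde in the presence of an acetate, keep the C4=C5 geometry, and give 6R.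

**C7–C8 bond and the two stereocentres (28 ⇒ 27 ⇒ 26 ⇒ 25 ⇒ 23 + 15).** Aldehyde 28 comes from alcohol 27 by oxidation, 27 from imide 26 by reductive removal of the auxiliary, and 26 from aldol adduct 25 by silylation. Cutting C7–C8 in 25 gives the β,γ-unsaturated imide 23 and aldehyde 15. The cut is placed here because the C7/C8 syn relationship is the signature of an auxiliary-controlled syn aldol, and because it divides the chain into a four-carbon piece (C6, C7, C11–C13) and the long C8–C5 piece. The reduction must spare the C15 acetate, which is why a mild borohydride is planned and not an aluminium hydride.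

**Imide (23 ⇒ 20 + 21; 20 ⇒ 19 ⇒ 18 ⇒ 16).** The imide is cut at the N–acyl bond into acid 20 and oxazolidinone 21. Acid 20 maps onto the itaconate skeleton of 16: the non-conjugated carboxyl becomes C6, the conjugated carboxyl is reduced to the C12 hydroxymethyl group, and the methylene is C13. C12 is carried at the alcohol level because an ester there could not be told apart from the imide when C6 is reduced.

**Iodoalkene and C3–C4 (15 ⇒ 14 ⇒ 13 ⇒ 12 ⇒ 11 ⇒ 9 ⇒ 8; 8 ⇒ 6 + 7).** Aldehyde 15 is taken back through alcohol 14, its 4-methoxybenzyl ether 13 and allylic alcohol 12 to the iodoacrylic acid 11. In 11 the C4=C5 geometry (iodine cis to C3, trans to the carboxyl that becomes C15) arises from decarboxylative elimination of the diiodomethyl malonate 9. C5 therefore enters as a diiodomethyl group on malonate 8, and the C3–C4 bond is cut to give primary iodide 6 and diethyl malonate 7. A carbometalation across a C4≡C5 alkyne was set aside: with ether oxygen at C15 the metal is steered onto C4 and the adduct collapses to an allene, and with the free alkoxide the addition turns anti and puts iodine cis to C15.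

**E olefin C1=C10 (6 ⇒ 5 ⇒ 2 ⇒ 1).** Iodide 6 comes from alcohol 5, in which C2 and C3 were added together as a two-carbon electrophile opened by the alkenylalanate 4. The alanate stems from syn-methylalumination of the protected alkynol 2, itself from 3-butyn-1-ol 1. The C1–C2 bond is cut here because the methylalumination fixes the E geometry and the C14 methyl group in one operation.

**Side-chain acid (35 ⇒ 34 ⇒ 33 ⇒ 31).** Acid 35 is the acetonide of diol acid 33, which is reached from the enantiopure bromohydrin acid 31 by replacing bromine with hydroxyl at the primary carbon. The quaternary stereocentre is bought, not made, and is never touched.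

## Alternatives that were turned down

**Alternative 1:** The ring would be unfolded from a six-membered ring made of C1–C6: the C8–C9 bond is formed while an extra C6–C1 bond is broken. The forward key step is an anionic oxy-Cope rearrangement. A strong potassium base turns a tertiary C6 hydroxyl into its alkoxide, the 1,5-diene C8=C7–C6–C1–C10=C9 (an enol ether on C6, an isopropenyl group on C1) undergoes the [3,3] shift, and protonation of the enolate at C7 gives the ten-membered ketone A1, fused at C7–C8 to a methoxy-tetrahydrofuran as a masked lactone.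
- For it: no high dilution is needed, the alkoxide-accelerated rearrangement pays for the ring strain, the E geometry of C1=C10 follows from a chair-like transition state, and the ring-cis C4=C5 olefin is inherited from the six-membered ring.
- Against it: C6 arrives as a ketone, so its configuration needs a separate reduction on a flexible ring next to C7, which is set only by enolate protonation and can epimerise. The C8 configuration depends on the facial course of the rearrangement and not on a reagent. The exo-methylene C13 is missing and would have to be added to the lactone late, beside an acetate and an allylic ester.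
- Comparison: A1 is stronger on the ring-forming event and on concentration. The chosen route offers in its place a C6 hydroxyl formed at the right oxidation level during ring closure, C7/C8 from an auxiliary-controlled aldol, and C11=C13 and the C15 acetate in place before cyclisation, so that four steps remain after the ring.

**Alternative 2:** The ring would be cut between the two allylic methylenes C2 and C3. In the forward key step a potassium amide base deprotonates an allylic sulfone at C3 and the carbanion displaces a primary allylic chloride at C2, closing the ring to sulfone A2 as a mixture at C3.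
- For it: carbanion alkylation is a proven way to medium and large carbocycles, no stereocentre is at stake in the ring closure, and all three ring stereocentres exist beforehand.
- Against it: the sulfone must then be removed reductively. Because it is allylic to C4=C5, the intermediate allyl anion or radical can scramble the position and geometry of that olefin, and the reductant threatens the allylic oxygen substituents at C15 and C6. C6 has to be created in an open chain without the bias of the ring. Four different protecting groups are needed, and two of them (at O15 and O6) must be exchanged for esters after cyclisation.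
- Comparison: A2 is as strong or stronger in the ring closure itself, since an SN2 alkylation is less delicate than addition to an enolisable aldehyde. The chosen route offers in its place no reductive step on the diene, fewer protecting-group exchanges, and ring and C6 formed together.

**Alternative 3:** The ten-membered ring would be derived from a bicyclo[5.3.0]decane by cleaving the central C6–C10 bond. The forward key step is a Grob fragmentation: a potassium alkoxide base deprotonates a tertiary C6 hydroxyl, the C6–C10 bond breaks as a sulfonate leaves C1, and the C6 ketone and the C1=C10 olefin form together to give enone A3.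
- For it: the concerted fragmentation transfers relative configuration into olefin geometry, so E at C1=C10 is stereospecific, the cis C4=C5 olefin is locked by the seven-membered ring, and no dilution is needed.
- Against it: it needs a bicycle with defined configuration at C1, C6 and the quaternary C10 in addition to C7 and C8, which is a long stereocontrolled synthesis. The product is a β-silyloxy ketone with an alkenyl-bearing α-stereocentre exposed to alkoxide, so C7 epimerisation, β-elimination of O8 and migration of C11=C13 into conjugation are all open. C6 is again a ketone to be reduced selectively.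
- Comparison: A3 is stronger on proof of the C1=C10 geometry at the moment of ring formation. The chosen route secures that geometry early by methylalumination and offers in its place a base-free ring closure and a much shorter path to the precursor.

Key step: step 19

## Route

Step 1
Reactants: 1 but-3-yn-1-ol
Product: 2 1-[(but-3-yn-1-yloxy)methyl]-4-methoxybenzene
Conditions: NaH, 4-methoxybenzyl chloride, Bu4NI (cat.), THF, 0 °C to rt
Reagents that add atoms: 4-methoxybenzyl chloride, COc1ccc(CCl)cc1
Why: Williamson ether synthesis on the primary alkoxide; the 4-methoxybenzyl ether is chosen because it should survive the aluminium, hydride and hot hydroxide steps ahead and be removed oxidatively beside an acetate and an alkenyl iodide.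

Step 2
Reactants: 2 1-[(but-3-yn-1-yloxy)methyl]-4-methoxybenzene
Product: 5 (3E)-6-[(4-methoxybenzyl)oxy]-4-methylhex-3-en-1-ol, via alkenyldimethylalane 3 (not isolated), via lithium alkenylalanate 4 (not isolated)
Conditions: Me3Al, Cp2ZrCl2 (cat.), CH2Cl2, 0 °C to rt; volatiles removed; n-BuLi, THF/hexane, -78 °C; ethylene oxide, -78 °C to rt
Reagents that add atoms: trimethylaluminium, C[Al](C)C; ethylene oxide, C1CO1
Why: Zirconium-catalysed syn-methylalumination (Negishi carboalumination) places the C14 methyl group on C10 and aluminium on C1; the derived ate complex opens the epoxide with retention at C1, so C2 ends trans to C9 and the E geometry of C1=C10 is fixed here.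

Step 3
Reactants: 5 (3E)-6-[(4-methoxybenzyl)oxy]-4-methylhex-3-en-1-ol
Product: 6 1-({[(3E)-6-iodo-3-methylhex-3-en-1-yl]oxy}methyl)-4-methoxybenzene
Conditions: I2, PPh3, imidazole, CH2Cl2, 0 °C
Reagents that add atoms: iodine, I-I
Why: Appel-type iodination of the primary alcohol by SN2 displacement of the oxyphosphonium ion; the trisubstituted olefin and the benzylic ether are inert.

Step 4
Reactants: 6 1-({[(3E)-6-iodo-3-methylhex-3-en-1-yl]oxy}methyl)-4-methoxybenzene; 7 diethyl malonate
Product: 8 diethyl 2-{(3E)-6-[(4-methoxybenzyl)oxy]-4-methylhex-3-en-1-yl}propanedioate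
Conditions: 7 (2.5 equiv), NaH, THF/DMF, 0 °C; then 6, 60 °C
Reagents that add atoms: none
Why: Malonic ester alkylation: the soft, weakly basic malonate anion displaces the primary iodide by SN2 and forms C3–C4; the excess of malonate should hold back dialkylation and elimination to the diene.

Step 5
Reactants: 8 diethyl 2-{(3E)-6-[(4-methoxybenzyl)oxy]-4-methylhex-3-en-1-yl}propanedioate
Product: 9 diethyl 2-(diiodomethyl)-2-{(3E)-6-[(4-methoxybenzyl)oxy]-4-methylhex-3-en-1-yl}propanedioate
Conditions: NaH, CHI3, Et2O, reflux
Reagents that add atoms: iodoform, IC(I)I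
Why: Diiodomethylation of a monosubstituted malonate: the malonate anion deprotonates iodoform, the triiodomethyl anion loses iodide, and the diiodocarbene is captured by the malonate anion, a far better carbene trap than the remote olefin; this brings in C5 with both iodine atoms.

Step 6
Reactants: 9 diethyl 2-(diiodomethyl)-2-{(3E)-6-[(4-methoxybenzyl)oxy]-4-methylhex-3-en-1-yl}propanedioate
Product: 11 (2E,5E)-2-(iodomethylidene)-8-[(4-methoxybenzyl)oxy]-6-methyloct-5-enoic acid, via dipotassium malonate 10 (not isolated)
Conditions: KOH, EtOH/H2O (3:1), reflux; then 1 M HCl, 0 °C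
Reagents that add atoms: potassium hydroxide, [K+].[OH-]
Why: Saponification followed by decarboxylative anti elimination of iodide (a Grob-type fragmentation of the β-iodo carboxylate); the iodine that stays should prefer the position between the alkyl chain and one carboxylate over the position between two carboxylates, so the acid forms with iodine trans to the carboxyl group and cis to C3, the geometry needed at C4=C5.

Step 7
Reactants: 11 (2E,5E)-2-(iodomethylidene)-8-[(4-methoxybenzyl)oxy]-6-methyloct-5-enoic acid
Product: 12 (2E,5E)-2-(iodomethylidene)-8-[(4-methoxybenzyl)oxy]-6-methyloct-5-en-1-ol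
Conditions: LiAlH4, Et2O, 0 °C
Reagents that add atoms: none
Why: Hydride reduction of the carboxylic acid to the primary allylic alcohol C15; at 0 °C in ether the alkenyl iodide and its geometry should be preserved, as with simpler 3-iodoacrylic acids.

Step 8
Reactants: 12 (2E,5E)-2-(iodomethylidene)-8-[(4-methoxybenzyl)oxy]-6-methyloct-5-en-1-ol
Product: 13 (2E,5E)-2-(iodomethylidene)-8-[(4-methoxybenzyl)oxy]-6-methyloct-5-en-1-yl acetate
Conditions: Ac2O, pyridine, DMAP (cat.), CH2Cl2, 0 °C
Reagents that add atoms: acetic anhydride, CC(=O)OC(C)=O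
Why: Nucleophile-catalysed acetylation of the only free hydroxyl; the C15 acetate of the target is in place from here on.

Step 9
Reactants: 13 (2E,5E)-2-(iodomethylidene)-8-[(4-methoxybenzyl)oxy]-6-methyloct-5-en-1-yl acetate
Product: 14 (2E,5E)-8-hydroxy-2-(iodomethylidene)-6-methyloct-5-en-1-yl acetate
Conditions: DDQ, CH2Cl2/pH 7 buffer, 0 °C
Reagents that add atoms: none
Why: Oxidative cleavage of the 4-methoxybenzyl ether by hydride abstraction and hydrolysis of the oxocarbenium ion; the acetate, the alkenyl iodide and the isolated olefin should not react under buffered conditions.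

Step 10
Reactants: 14 (2E,5E)-8-hydroxy-2-(iodomethylidene)-6-methyloct-5-en-1-yl acetate
Product: 15 (2E,5E)-2-(iodomethylidene)-6-methyl-8-oxooct-5-en-1-yl acetate
Conditions: Dess–Martin periodinane, NaHCO3, CH2Cl2, 0 °C; used at once
Reagents that add atoms: none
Why: Dess–Martin oxidation under buffered, base-free conditions should give the β,γ-unsaturated C8 aldehyde without migration of C1=C10 into conjugation; 3-methylalk-3-enals of this kind are used crude in aldol reactions for that reason.

Step 11
Reactants: 16 4-methoxy-2-methylidene-4-oxobutanoic acid (4-methyl hydrogen itaconate)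
Product: 18 methyl 3-(hydroxymethyl)but-3-enoate, via isobutyl carbonic anhydride 17 (not isolated)
Conditions: i-BuOCOCl, N-methylmorpholine, THF, -15 °C; then NaBH4, H2O, 0 °C
Reagents that add atoms: none
Why: Chemoselective reduction of a carboxylic acid beside an ester through its mixed carbonic anhydride: borohydride attacks the activated acyl carbon and reduces the resulting 2-substituted acrolein in the 1,2 sense, while the methyl ester is untouched; the conjugated carboxyl becomes the C12 hydroxymethyl group.

Step 12
Reactants: 18 methyl 3-(hydroxymethyl)but-3-enoate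
Product: 19 methyl 3-({[tert-butyl(dimethyl)silyl]oxy}methyl)but-3-enoate
Conditions: TBSCl, imidazole, DMF, 0 °C to rt
Reagents that add atoms: tert-butyldimethylsilyl chloride, CC(C)(C)[Si](C)(C)Cl
Why: Silylation of the primary allylic alcohol, run on the crude hydroxy ester so that it cannot lactonise.

Step 13
Reactants: 19 methyl 3-({[tert-butyl(dimethyl)silyl]oxy}methyl)but-3-enoate
Product: 20 3-({[tert-butyl(dimethyl)silyl]oxy}methyl)but-3-enoic acid
Conditions: LiOH·H2O, THF/H2O, 0 °C; then 1 M HCl to pH 4, 0 °C
Reagents that add atoms: lithium hydroxide, [Li+].[OH-]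
Why: Saponification of the methyl ester; attack at the acyl carbon is faster than α-deprotonation, and once the carboxylate has formed the β,γ-olefin should no longer migrate.

Step 14
Reactants: 20 3-({[tert-butyl(dimethyl)silyl]oxy}methyl)but-3-enoic acid; 21 (4R)-4-benzyl-1,3-oxazolidin-2-one
Product: 23 (4R)-4-benzyl-3-[3-({[tert-butyl(dimethyl)silyl]oxy}methyl)but-3-enoyl]-1,3-oxazolidin-2-one, via pivalic mixed anhydride 22 (not isolated)
Conditions: PivCl, Et3N, THF, -20 °C; then 21, LiCl, -20 °C to rt
Reagents that add atoms: none
Why: N-Acylation of the oxazolidinone through the mixed pivalic anhydride, which is attacked at the less hindered acyl carbon; the lithium chloride/triethylamine variant avoids strong base and should keep the olefin out of conjugation.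

Step 15
Reactants: 23 (4R)-4-benzyl-3-[3-({[tert-butyl(dimethyl)silyl]oxy}methyl)but-3-enoyl]-1,3-oxazolidin-2-one; 15 (2E,5E)-2-(iodomethylidene)-6-methyl-8-oxooct-5-en-1-yl acetate
Product: 25 (4R)-4-benzyl-3-[(2R,3S,5E,9E)-9-(acetoxymethyl)-2-(3-{[tert-butyl(dimethyl)silyl]oxy}prop-1-en-2-yl)-3-hydroxy-10-iodo-5-methyldeca-5,9-dienoyl]-1,3-oxazolidin-2-one, via dibutylboron enolate 24 (not isolated)
Conditions: Bu2BOTf, Et3N, CH2Cl2, -78 to 0 °C; then 15, -78 to 0 °C; pH 7 buffer, MeOH, H2O2, 0 °C
Reagents that add atoms: none
Why: Evans syn-aldol reaction: soft enolisation gives the Z boron dienolate, which reacts at its α-carbon through a chair Zimmerman–Traxler transition state on the face away from the benzyl group of the dipole-minimised auxiliary; this sets C7 and C8 with C11 and O8 syn in the chain zigzag, in the absolute sense dictated by the (R)-auxiliary.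

Step 16
Reactants: 25 the aldol adduct named in step 15
Product: 26 (4R)-4-benzyl-3-[(2R,3S,5E,9E)-9-(acetoxymethyl)-3-{[tert-butyl(dimethyl)silyl]oxy}-2-(3-{[tert-butyl(dimethyl)silyl]oxy}prop-1-en-2-yl)-10-iodo-5-methyldeca-5,9-dienoyl]-1,3-oxazolidin-2-one
Conditions: TBSOTf, 2,6-lutidine, CH2Cl2, -78 to 0 °C
Reagents that add atoms: tert-butyldimethylsilyl triflate, CC(C)(C)[Si](C)(C)OS(=O)(=O)C(F)(F)F
Why: Silylation of the secondary C8 hydroxyl with the silyl triflate; it blocks retro-aldol cleavage and keeps O8 masked until the lactone is closed.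

Step 17
Reactants: 26 the bis-silyl imide named in step 16
Product: 27 (2S,3S,5E,9E)-9-(acetoxymethyl)-3-{[tert-butyl(dimethyl)silyl]oxy}-2-(3-{[tert-butyl(dimethyl)silyl]oxy}prop-1-en-2-yl)-10-iodo-5-methyldeca-5,9-dien-1-ol
Conditions: NaBH4, THF/H2O (4:1), 0 °C to rt
Reagents that add atoms: none
Why: Reductive removal of the auxiliary: borohydride attacks the activated exocyclic imide carbonyl, the hemiaminal collapses to the aldehyde, and this is reduced to the C6 alcohol; an isolated acetate reacts far more slowly with NaBH4 under these conditions, and the oxazolidinone is recovered.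

Step 18
Reactants: 27 the C6 alcohol named in step 17
Product: 28 (2R,3S,5E,9E)-9-(acetoxymethyl)-3-{[tert-butyl(dimethyl)silyl]oxy}-2-(3-{[tert-butyl(dimethyl)silyl]oxy}prop-1-en-2-yl)-10-iodo-5-methyldeca-5,9-dienal
Conditions: Dess–Martin periodinane, NaHCO3, CH2Cl2, 0 °C; used without purification
Reagents that add atoms: none
Why: Dess–Martin oxidation of the primary alcohol without base, so that C7 should not epimerise, the β-silyloxy group should not be eliminated and C11=C13 should stay out of conjugation.

Step 19
Reactants: 28 the iodo aldehyde named in step 18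
Product: 30 (1(10)E,4E,6R,7S,8S)-15-acetoxy-8,12-bis{[tert-butyl(dimethyl)silyl]oxy}germacra-1(10),4,11(13)-trien-6-ol, via alkenylchromium dichloride 29 (not isolated)
Conditions: CrCl2 (10 equiv), NiCl2 (1 mol% of the CrCl2), degassed DMSO, rt, slow addition of 28 to 0.003 M; aqueous ethylenediamine work-up
Reagents that add atoms: none
Why: The reaction is an intramolecular Nozaki–Hiyama–Kishi coupling: divalent chromium reduces NiCl2 to zerovalent nickel, which inserts into the C5–I bond with retention, the alkenyl group passes to trivalent chromium, and the alkenylchromium 29 adds to the C6 aldehyde to give a chromium alkoxide that is hydrolysed on work-up. The closest known reaction type is the nickel/chromium-mediated macrocyclisation of alkenyl iodides onto aldehydes, which has closed medium and large carbocycles. The ten-membered ring is closed by C5–C6 bond formation in a 10-exo-trig addition, run by slow addition at high dilution so that ring closure should outrun intermolecular coupling. The new stereocentre C6 is controlled by the adjacent stereocentre C7: in the cyclising conformer the tether through C8 is gauche to the forming bond, the bulky C11 branch is anti to it, and the chromium-bound oxygen takes the open sector beside H7 and not the crowded sector between C8 and C11, which should give 6R (O6 syn to C11 in the chain zigzag). The C4=C5 geometry is carried over from the iodide, because alkenylnickel and alkenylchromium intermediates do not isomerise. The step needs chemoselectivity for the aldehyde over the acetate, the silyl ethers and the olefins, which the oxophilic and weakly basic organochromium reagent provides. It also needs the α-branched, β,γ-unsaturated, β-silyloxy aldehyde to survive, which the neutral, non-enolising conditions secure. The C15 acetate is not on the carbon β to the metal and cannot be lost by β-elimination, and the product carries the free C6 hydroxyl that is acylated next.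

Step 20
Reactants: 31 (2S)-3-bromo-2-hydroxy-2-methylpropanoic acid
Product: 33 (2R)-2,3-dihydroxy-2-methylpropanoic acid, via sodium epoxycarboxylate 32 (not isolated)
Conditions: NaOH (3 equiv), H2O, 0 to 60 °C; then HCl to pH 2; evaporation; extraction into acetone
Reagents that add atoms: sodium hydroxide, [Na+].[OH-]
Why: Base closes the bromohydrin to the epoxide carboxylate, and hydroxide opens it by SN2 at the primary carbon; the C–O bond at the quaternary centre is never broken, so the configuration is retained and only the descriptor changes from S to R with the priorities.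

Step 21
Reactants: 33 (2R)-2,3-dihydroxy-2-methylpropanoic acid
Product: 34 methyl (4R)-2,2,4-trimethyl-1,3-dioxolane-4-carboxylate
Conditions: 2,2-dimethoxypropane, MeOH, TsOH·H2O (cat.), reflux
Reagents that add atoms: 2,2-dimethoxypropane, COC(C)(C)OC; methanol, CO
Why: One-pot Fischer esterification and acetonide formation, driven by the ketal as water scavenger, as in the preparation of tartrate acetonide esters; esterification prevents the competing dioxolanone of the α-hydroxy acid.

Step 22
Reactants: 34 methyl (4R)-2,2,4-trimethyl-1,3-dioxolane-4-carboxylate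
Product: 35 (4R)-2,2,4-trimethyl-1,3-dioxolane-4-carboxylic acid
Conditions: LiOH·H2O, THF/H2O, 0 °C to rt; then 1 M HCl to pH 3, 0 °C
Reagents that add atoms: lithium hydroxide, [Li+].[OH-]
Why: Saponification of the methyl ester; the stereocentre has no α-hydrogen and cannot epimerise, and brief cold acidification should spare the acetonide.

Step 23
Reactants: 30 the ring alcohol named in step 19; 35 (4R)-2,2,4-trimethyl-1,3-dioxolane-4-carboxylic acid
Product: 37 (1(10)E,4E,6R,7S,8S)-15-acetoxy-8,12-bis{[tert-butyl(dimethyl)silyl]oxy}germacra-1(10),4,11(13)-trien-6-yl (4R)-2,2,4-trimethyl-1,3-dioxolane-4-carboxylate, via Yamaguchi mixed anhydride 36 (not isolated)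
Conditions: 2,4,6-trichlorobenzoyl chloride, Et3N, THF, rt; then 30, DMAP, toluene, rt to 40 °C
Reagents that add atoms: none
Why: Yamaguchi esterification: DMAP attacks the mixed anhydride at the aliphatic acyl group and the acylpyridinium ion acylates the hindered secondary allylic C6 alcohol with retention at C6; the tied-back acetonide keeps the quaternary acid compact, and O6 is acylated before O8 is freed because both are 1,4 to C12.

Step 24
Reactants: 37 the ester named in step 23
Product: 38 (1(10)E,4E,6R,7R,8S)-15-acetoxy-8,12-dihydroxygermacra-1(10),4,11(13)-trien-6-yl (4R)-2,2,4-trimethyl-1,3-dioxolane-4-carboxylate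
Conditions: HF·pyridine, pyridine, THF, 0 °C to rt
Reagents that add atoms: none
Why: Fluoride-mediated cleavage of both silyl ethers under buffered, slightly acidic conditions, which should leave the acetonide and the three esters intact and should not favour acyl migration from O6 to O8.

Step 25
Reactants: 38 the diol named in step 24
Product: 41 (1(10)E,4E,6R,7R,8S)-15-acetoxy-6-{[(4R)-2,2,4-trimethyl-1,3-dioxolane-4-carbonyl]oxy}germacra-1(10),4,11(13)-trien-12,8-olide, via hydroxy enal 39 (not isolated), via lactol 40 (not isolated)
Conditions: TEMPO (0.2 equiv), PhI(OAc)2 (3 equiv), CH2Cl2, rt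
Reagents that add atoms: none
Why: Nitroxyl-catalysed oxidation is selective for the primary allylic alcohol; the enal is captured by the C8 hydroxyl as the five-membered lactol, which is oxidised on to the α-methylene-γ-butyrolactone, and C7 and C8 (trans ring fusion) are not touched.

Step 26
Reactants: 41 the lactone acetonide named in step 25
Product: 42 (1(10)E,4E,6R,7R,8S)-15-acetoxy-6-{[(2R)-2,3-dihydroxy-2-methylpropanoyl]oxy}germacra-1(10),4,11(13)-trien-12,8-olide
Conditions: AcOH/H2O (4:1), 45 °C
Reagents that add atoms: none
Why: Acid-catalysed hydrolysis of the isopropylidene ketal releases the 1,2-diol of the side chain; dilute acetic acid is chosen as mild enough for the allylic esters, the methylene lactone and the 1,5-diene.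

## Compound list

1 | but-3-yn-1-ol | C#CCCO | starting material
2 | 1-[(but-3-yn-1-yloxy)methyl]-4-methoxybenzene | C#CCCOCc1ccc(OC)cc1 | intermediate
3 | [(1E)-4-[(4-methoxybenzyl)oxy]-2-methylbut-1-en-1-yl]dimethylalane (not isolated) | C[Al](C)/C=C(\C)CCOCc1ccc(OC)cc1 | intermediate
4 | lithium butyl[(1E)-4-[(4-methoxybenzyl)oxy]-2-methylbut-1-en-1-yl]dimethylalanate (not isolated) | [Li+].CCCC[Al-](C)(C)/C=C(\C)CCOCc1ccc(OC)cc1 | intermediate
5 | (3E)-6-[(4-methoxybenzyl)oxy]-4-methylhex-3-en-1-ol | OCC/C=C(\C)CCOCc1ccc(OC)cc1 | intermediate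
6 | 1-({[(3E)-6-iodo-3-methylhex-3-en-1-yl]oxy}methyl)-4-methoxybenzene | ICC/C=C(\C)CCOCc1ccc(OC)cc1 | intermediate
7 | diethyl propanedioate (diethyl malonate) | CCOC(=O)CC(=O)OCC | starting material
8 | diethyl 2-{(3E)-6-[(4-methoxybenzyl)oxy]-4-methylhex-3-en-1-yl}propanedioate | CCOC(=O)C(CC/C=C(\C)CCOCc1ccc(OC)cc1)C(=O)OCC | intermediate
9 | diethyl 2-(diiodomethyl)-2-{(3E)-6-[(4-methoxybenzyl)oxy]-4-methylhex-3-en-1-yl}propanedioate | CCOC(=O)C(CC/C=C(\C)CCOCc1ccc(OC)cc1)(C(I)I)C(=O)OCC | intermediate
10 | dipotassium 2-(diiodomethyl)-2-{(3E)-6-[(4-methoxybenzyl)oxy]-4-methylhex-3-en-1-yl}propanedioate (not isolated) | [K+].[K+].[O-]C(=O)C(CC/C=C(\C)CCOCc1ccc(OC)cc1)(C(I)I)C([O-])=O | intermediate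
11 | (2E,5E)-2-(iodomethylidene)-8-[(4-methoxybenzyl)oxy]-6-methyloct-5-enoic acid (iodine cis to the C3 chain) | OC(=O)/C(CC/C=C(\C)CCOCc1ccc(OC)cc1)=C/I | intermediate
12 | (2E,5E)-2-(iodomethylidene)-8-[(4-methoxybenzyl)oxy]-6-methyloct-5-en-1-ol | OC/C(CC/C=C(\C)CCOCc1ccc(OC)cc1)=C/I | intermediate
13 | (2E,5E)-2-(iodomethylidene)-8-[(4-methoxybenzyl)oxy]-6-methyloct-5-en-1-yl acetate | CC(=O)OC/C(CC/C=C(\C)CCOCc1ccc(OC)cc1)=C/I | intermediate
14 | (2E,5E)-8-hydroxy-2-(iodomethylidene)-6-methyloct-5-en-1-yl acetate | CC(=O)OC/C(CC/C=C(\C)CCO)=C/I | intermediate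
15 | (2E,5E)-2-(iodomethylidene)-6-methyl-8-oxooct-5-en-1-yl acetate (C8 aldehyde) | CC(=O)OC/C(CC/C=C(\C)CC=O)=C/I | intermediate
16 | 4-methoxy-2-methylidene-4-oxobutanoic acid (4-methyl hydrogen itaconate) | C=C(CC(=O)OC)C(=O)O | starting material
17 | mixed anhydride of 16 with isobutyl hydrogen carbonate (not isolated) | C=C(CC(=O)OC)C(=O)OC(=O)OCC(C)C | intermediate
18 | methyl 3-(hydroxymethyl)but-3-enoate | C=C(CO)CC(=O)OC | intermediate
19 | methyl 3-({[tert-butyl(dimethyl)silyl]oxy}methyl)but-3-enoate | C=C(CO[Si](C)(C)C(C)(C)C)CC(=O)OC | intermediate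
20 | 3-({[tert-butyl(dimethyl)silyl]oxy}methyl)but-3-enoic acid | C=C(CO[Si](C)(C)C(C)(C)C)CC(=O)O | intermediate
21 | (4R)-4-benzyl-1,3-oxazolidin-2-one | O=C1N[C@H](Cc2ccccc2)CO1 | starting material
22 | mixed anhydride of 20 with pivalic acid (not isolated) | C=C(CO[Si](C)(C)C(C)(C)C)CC(=O)OC(=O)C(C)(C)C | intermediate
23 | (4R)-4-benzyl-3-[3-({[tert-butyl(dimethyl)silyl]oxy}methyl)but-3-enoyl]-1,3-oxazolidin-2-one | C=C(CO[Si](C)(C)C(C)(C)C)CC(=O)N1[C@H](Cc2ccccc2)COC1=O | intermediate
24 | (Z)-dibutylboron dienolate of 23 (not isolated) | CCCCB(CCCC)O/C(=C\C(=C)CO[Si](C)(C)C(C)(C)C)N1[C@H](Cc2ccccc2)COC1=O | intermediate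
25 | (4R)-4-benzyl-3-[(2R,3S,5E,9E)-9-(acetoxymethyl)-2-(3-{[tert-butyl(dimethyl)silyl]oxy}prop-1-en-2-yl)-3-hydroxy-10-iodo-5-methyldeca-5,9-dienoyl]-1,3-oxazolidin-2-one (7R,8S in ring numbering) | O=C(N1[C@H](Cc2ccccc2)COC1=O)[C@H](C(=C)CO[Si](C)(C)C(C)(C)C)[C@@H](O)C/C(C)=C/CC/C(COC(C)=O)=C\I | intermediate
26 | C8 tert-butyldimethylsilyl ether of 25 (2R,3S,5E,9E) | O=C(N1[C@H](Cc2ccccc2)COC1=O)[C@H](C(=C)CO[Si](C)(C)C(C)(C)C)[C@@H](O[Si](C)(C)C(C)(C)C)C/C(C)=C/CC/C(COC(C)=O)=C\I | intermediate
27 | (2S,3S,5E,9E)-9-(acetoxymethyl)-3-{[tert-butyl(dimethyl)silyl]oxy}-2-(3-{[tert-butyl(dimethyl)silyl]oxy}prop-1-en-2-yl)-10-iodo-5-methyldeca-5,9-dien-1-ol | OC[C@H](C(=C)CO[Si](C)(C)C(C)(C)C)[C@@H](O[Si](C)(C)C(C)(C)C)C/C(C)=C/CC/C(COC(C)=O)=C\I | intermediate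
28 | (2R,3S,5E,9E)-9-(acetoxymethyl)-3-{[tert-butyl(dimethyl)silyl]oxy}-2-(3-{[tert-butyl(dimethyl)silyl]oxy}prop-1-en-2-yl)-10-iodo-5-methyldeca-5,9-dienal (C6 aldehyde, C5 iodide cis to C3) | O=C[C@H](C(=C)CO[Si](C)(C)C(C)(C)C)[C@@H](O[Si](C)(C)C(C)(C)C)C/C(C)=C/CC/C(COC(C)=O)=C\I | intermediate
29 | alkenylchromium dichloride derived from 28, chromium in place of iodine at C5 (not isolated) | O=C[C@H](C(=C)CO[Si](C)(C)C(C)(C)C)[C@@H](O[Si](C)(C)C(C)(C)C)C/C(C)=C/CC/C(COC(C)=O)=C\[Cr](Cl)Cl | intermediate
30 | (1(10)E,4E,6R,7S,8S)-15-acetoxy-8,12-bis{[tert-butyl(dimethyl)silyl]oxy}germacra-1(10),4,11(13)-trien-6-ol | C=C(CO[Si](C)(C)C(C)(C)C)[C@@H]1[C@@H](O[Si](C)(C)C(C)(C)C)C/C(C)=C/CC/C(COC(C)=O)=C\[C@H]1O | intermediate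
31 | (2S)-3-bromo-2-hydroxy-2-methylpropanoic acid | OC(=O)[C@](C)(O)CBr | starting material
32 | sodium (2R)-2-methyloxirane-2-carboxylate (not isolated) | [Na+].[O-]C(=O)[C@@]1(C)CO1 | intermediate
33 | (2R)-2,3-dihydroxy-2-methylpropanoic acid | OC(=O)[C@](C)(O)CO | intermediate
34 | methyl (4R)-2,2,4-trimethyl-1,3-dioxolane-4-carboxylate | COC(=O)[C@@]1(C)COC(C)(C)O1 | intermediate
35 | (4R)-2,2,4-trimethyl-1,3-dioxolane-4-carboxylic acid | OC(=O)[C@@]1(C)COC(C)(C)O1 | intermediate
36 | mixed anhydride of 35 with 2,4,6-trichlorobenzoic acid (not isolated) | O=C(OC(=O)c1c(Cl)cc(Cl)cc1Cl)[C@@]1(C)COC(C)(C)O1 | intermediate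
37 | (1(10)E,4E,6R,7S,8S)-15-acetoxy-8,12-bis{[tert-butyl(dimethyl)silyl]oxy}germacra-1(10),4,11(13)-trien-6-yl (4R)-2,2,4-trimethyl-1,3-dioxolane-4-carboxylate | C=C(CO[Si](C)(C)C(C)(C)C)[C@@H]1[C@@H](O[Si](C)(C)C(C)(C)C)C/C(C)=C/CC/C(COC(C)=O)=C\[C@H]1OC(=O)[C@@]2(C)COC(C)(C)O2 | intermediate
38 | (1(10)E,4E,6R,7R,8S)-15-acetoxy-8,12-dihydroxygermacra-1(10),4,11(13)-trien-6-yl (4R)-2,2,4-trimethyl-1,3-dioxolane-4-carboxylate | C=C(CO)[C@@H]1[C@@H](O)C/C(C)=C/CC/C(COC(C)=O)=C\[C@H]1OC(=O)[C@@]2(C)COC(C)(C)O2 | intermediate
39 | (1(10)E,4E,6R,7R,8S)-15-acetoxy-8-hydroxy-12-oxogermacra-1(10),4,11(13)-trien-6-yl (4R)-2,2,4-trimethyl-1,3-dioxolane-4-carboxylate (not isolated) | C=C(C=O)[C@@H]1[C@@H](O)C/C(C)=C/CC/C(COC(C)=O)=C\[C@H]1OC(=O)[C@@]2(C)COC(C)(C)O2 | intermediate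
40 | lactol of 39, 8,12-epoxy-12-hydroxy compound, both C12 epimers (not isolated) | C=C1C(O)O[C@H]2C/C(C)=C/CC/C(COC(C)=O)=C\[C@@H](OC(=O)[C@@]3(C)COC(C)(C)O3)[C@H]12 | intermediate
41 | (1(10)E,4E,6R,7R,8S)-15-acetoxy-6-{[(4R)-2,2,4-trimethyl-1,3-dioxolane-4-carbonyl]oxy}germacra-1(10),4,11(13)-trien-12,8-olide | C=C1C(=O)O[C@H]2C/C(C)=C/CC/C(COC(C)=O)=C\[C@@H](OC(=O)[C@@]3(C)COC(C)(C)O3)[C@H]12 | intermediate
42 | (1(10)E,4E,6R,7R,8S)-15-acetoxy-6-{[(2R)-2,3-dihydroxy-2-methylpropanoyl]oxy}germacra-1(10),4,11(13)-trien-12,8-olide (CNP0426025.2) | C=C1C(=O)O[C@H]2C/C(C)=C/CC/C(COC(C)=O)=C\[C@@H](OC(=O)[C@](C)(O)CO)[C@H]12 | target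

## Step count and risk

Total step count: 26 (steps 1–10 to aldehyde 15, steps 11–14 to imide 23, steps 15–19 to ring alcohol 30, steps 20–22 to acid 35, steps 23–26 to the target).
Longest linear sequence: 19 steps from 1 (steps 1–10, 15–19 and 23–26).

Least certain steps:

**Step 19 (key step).** The most likely failure is poor or reversed facial selectivity at C6, because the preference rests on a conformational argument for a flexible ten-membered transition state. Intermolecular coupling and loss of the aldehyde by enolisation come next and are countered by dilution and by using 28 at once. The fallback sets out from 28 and comes back at 37. If the cyclisation gives mainly the C6 epimer, (1(10)E,4E,6S,7S,8S)-15-acetoxy-8,12-bis{[tert-butyl(dimethyl)silyl]oxy}germacra-1(10),4,11(13)-trien-6-ol F1, this alcohol is esterified with acid 35 under Mitsunobu conditions (PPh3, diisopropyl azodicarboxylate, toluene, 0 °C). The side chain then enters with inversion at C6 and 37 is reached directly. A mixture would be separated, the 6R part esterified as in step 23 and the 6S part by the Mitsunobu reaction, so that both converge on 37.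

**Step 6.** The most likely failure is incomplete stereoselection in the decarboxylative elimination (an E/Z mixture at C4=C5), or stalling of the saponification at the quaternary diester under conditions harsh enough to degrade the material. The fallback sets out from 6 and comes back at 13, and draws the geometry from a syn hydrometalation instead:
- Iodide 6 alkylates lithium (trimethylsilyl)acetylide (THF/DMPU) to give trimethyl{(5E)-8-[(4-methoxybenzyl)oxy]-6-methyloct-5-en-1-yn-1-yl}silane F2.
- Palladium-catalysed syn-hydrostannation (Bu3SnH, PdCl2(PPh3)2, THF) is expected to place tin on C4, remote from silicon, giving the stannane tributyl{(1E,5E)-8-[(4-methoxybenzyl)oxy]-6-methyl-1-(trimethylsilyl)octa-1,5-dien-2-yl}stannane F3.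
- Tin–lithium exchange (n-BuLi, -78 °C) and trapping with paraformaldehyde give, with retention, (2E,5E)-8-[(4-methoxybenzyl)oxy]-6-methyl-2-[(trimethylsilyl)methylidene]oct-5-en-1-ol F4, which is acetylated to its acetate F5.
- Iododesilylation with N-iodosuccinimide in acetonitrile replaces silicon by iodine with retention and gives 13.

**Step 17.** The most likely failure is loss of the C15 acetate, or slow reduction of the hindered imide with silyl migration from O8 to O6, because the selectivity between imide and acetate is only kinetic. The fallback sets out from 26 and comes back at 27. Both the imide and the acetate are reduced on purpose with LiBH4 (THF/MeOH, 0 °C) to the diol (2S,3S,5E,9E)-3-{[tert-butyl(dimethyl)silyl]oxy}-2-(3-{[tert-butyl(dimethyl)silyl]oxy}prop-1-en-2-yl)-9-(hydroxymethyl)-10-iodo-5-methyldeca-5,9-dien-1-ol F6. The unhindered allylic C15 hydroxyl is then acetylated selectively (vinyl acetate with Burkholderia cepacia lipase in tert-butyl methyl ether, or AcCl with 2,4,6-collidine at -78 °C). The C6 hydroxyl is shielded by the branched C7 and its silyloxy neighbour, so 27 should result.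

**Step 26.** The most likely failure is acid-induced transannular cyclisation of the 1,5-diene or solvolysis of the allylic esters before the ester-deactivated dioxolane opens. The fallback sets out from 33 and 30 and comes back at 42 without any acid at the end:
- Acid 33 is persilylated (Et3SiOTf, 2,6-lutidine) to triethylsilyl (2R)-2-methyl-2,3-bis[(triethylsilyl)oxy]propanoate F7.
- The silyl ester is cleaved with K2CO3 in aqueous methanol to (2R)-2-methyl-2,3-bis[(triethylsilyl)oxy]propanoic acid F8.
- Yamaguchi esterification with 30 gives the ester (1(10)E,4E,6R,7S,8S)-15-acetoxy-8,12-bis{[tert-butyl(dimethyl)silyl]oxy}germacra-1(10),4,11(13)-trien-6-yl (2R)-2-methyl-2,3-bis[(triethylsilyl)oxy]propanoate F9.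
- HF·pyridine removes all four silyl groups to the tetraol (1(10)E,4E,6R,7R,8S)-15-acetoxy-8,12-dihydroxygermacra-1(10),4,11(13)-trien-6-yl (2R)-2,3-dihydroxy-2-methylpropanoate F10.
- MnO2 in CH2Cl2 oxidises only the allylic C12 hydroxyl and closes the lactone through the lactol to give 42.

## Further compounds

F1 | step 19 | (1(10)E,4E,6S,7S,8S)-15-acetoxy-8,12-bis{[tert-butyl(dimethyl)silyl]oxy}germacra-1(10),4,11(13)-trien-6-ol (C6 epimer of 30) | C=C(CO[Si](C)(C)C(C)(C)C)[C@@H]1[C@@H](O[Si](C)(C)C(C)(C)C)C/C(C)=C/CC/C(COC(C)=O)=C\[C@@H]1O
F2 | step 6 | trimethyl{(5E)-8-[(4-methoxybenzyl)oxy]-6-methyloct-5-en-1-yn-1-yl}silane | C[Si](C)(C)C#CCC/C=C(\C)CCOCc1ccc(OC)cc1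
F3 | step 6 | tributyl{(1E,5E)-8-[(4-methoxybenzyl)oxy]-6-methyl-1-(trimethylsilyl)octa-1,5-dien-2-yl}stannane (tin trans to silicon) | CCCC[Sn](CCCC)(CCCC)/C(CC/C=C(\C)CCOCc1ccc(OC)cc1)=C/[Si](C)(C)C
F4 | step 6 | (2E,5E)-8-[(4-methoxybenzyl)oxy]-6-methyl-2-[(trimethylsilyl)methylidene]oct-5-en-1-ol (silicon cis to the C3 chain) | OC/C(CC/C=C(\C)CCOCc1ccc(OC)cc1)=C/[Si](C)(C)C
F5 | step 6 | (2E,5E)-8-[(4-methoxybenzyl)oxy]-6-methyl-2-[(trimethylsilyl)methylidene]oct-5-en-1-yl acetate | CC(=O)OC/C(CC/C=C(\C)CCOCc1ccc(OC)cc1)=C/[Si](C)(C)C
F6 | step 17 | (2S,3S,5E,9E)-3-{[tert-butyl(dimethyl)silyl]oxy}-2-(3-{[tert-butyl(dimethyl)silyl]oxy}prop-1-en-2-yl)-9-(hydroxymethyl)-10-iodo-5-methyldeca-5,9-dien-1-ol | OC[C@H](C(=C)CO[Si](C)(C)C(C)(C)C)[C@@H](O[Si](C)(C)C(C)(C)C)C/C(C)=C/CC/C(CO)=C\I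
F7 | step 26 | triethylsilyl (2R)-2-methyl-2,3-bis[(triethylsilyl)oxy]propanoate | CC[Si](CC)(CC)OC[C@@](C)(O[Si](CC)(CC)CC)C(=O)O[Si](CC)(CC)CC
F8 | step 26 | (2R)-2-methyl-2,3-bis[(triethylsilyl)oxy]propanoic acid | CC[Si](CC)(CC)OC[C@@](C)(O[Si](CC)(CC)CC)C(=O)O
F9 | step 26 | (1(10)E,4E,6R,7S,8S)-15-acetoxy-8,12-bis{[tert-butyl(dimethyl)silyl]oxy}germacra-1(10),4,11(13)-trien-6-yl (2R)-2-methyl-2,3-bis[(triethylsilyl)oxy]propanoate | C=C(CO[Si](C)(C)C(C)(C)C)[C@@H]1[C@@H](O[Si](C)(C)C(C)(C)C)C/C(C)=C/CC/C(COC(C)=O)=C\[C@H]1OC(=O)[C@](C)(O[Si](CC)(CC)CC)CO[Si](CC)(CC)CC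
F10 | step 26 | (1(10)E,4E,6R,7R,8S)-15-acetoxy-8,12-dihydroxygermacra-1(10),4,11(13)-trien-6-yl (2R)-2,3-dihydroxy-2-methylpropanoate | C=C(CO)[C@@H]1[C@@H](O)C/C(C)=C/CC/C(COC(C)=O)=C\[C@H]1OC(=O)[C@](C)(O)CO
A1 | alternative 1 | ten-membered C6 ketone fused at C7–C8 to a 2-methoxytetrahydrofuran, C15 as tert-butyldimethylsilyl ether | C1C(OC)O[C@H]2C/C(C)=C/CC/C(CO[Si](C)(C)C(C)(C)C)=C\C(=O)[C@H]12
A2 | alternative 2 | ten-membered 1(10),4-diene with phenylsulfonyl on C3 (both C3 epimers), O6 as 4-methoxybenzyl ether, O8 and O12 as tert-butyldimethylsilyl ethers, O15 as tert-butyldiphenylsilyl ether | C=C(CO[Si](C)(C)C(C)(C)C)[C@@H]1[C@@H](O[Si](C)(C)C(C)(C)C)C/C(C)=C/CC(S(=O)(=O)c2ccccc2)/C(CO[Si](c2ccccc2)(c2ccccc2)C(C)(C)C)=C\[C@H]1OCc1ccc(OC)cc1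
A3 | alternative 3 | ten-membered cross-conjugated C6 ketone with E C1=C10 and ring-cis C4=C5, O15 as 4-methoxybenzyl ether, O8 and O12 as tert-butyldimethylsilyl ethers | C=C(CO[Si](C)(C)C(C)(C)C)[C@@H]1[C@@H](O[Si](C)(C)C(C)(C)C)C/C(C)=C/CC/C(COCc2ccc(OC)cc2)=C\C1=O
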